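## The problem

Balanophonin 12 is a phenylcoumaran neolignan built on a 2,3-dihydrobenzofuran. The benzo ring (ring A) carries a methoxy group at C7 and an (E)-propenal chain at C5. C2 carries a 4-hydroxy-3-methoxyphenyl group (ring B) and C3 a hydroxymethyl group. The two adjacent stereocentres are trans, (2R,3S), and they are not equal partners. C2 is a para-hydroxybenzylic aryl ether that ionises under acid and opens through a quinone methide under base, so its configuration is in effect dictated by C3. C3, once at the alcohol oxidation level, is configurationally fixed, so the absolute problem is C3 alone. The lability at C2, the enal (Michael acceptor, easily acetalised) and the free phenol rule out hydrogenolysis, strong base and hot mineral acid late in the route. The enal is therefore best attached last to a placeholder at C5. The feature that opens the key step is that the heterocycle is the formal sum of three simple parts. C3 bears exactly one extra carbon at the alcohol level, C2 bears an aryl ring whose para oxygen can carry a benzylic positive charge, and O1 sits on ring A ortho to C3a. Formaldehyde, the C=C bond of an (E)-2-hydroxystilbene and its phenol oxygen thus map onto the C3–CH2OH and O1–C2 bonds.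

## Retrosynthesis

**12 from 11 (O–Si).** The ring B phenol is kept as its triisopropylsilyl ether until the end, so the last step is buffered fluoride cleavage of 11. A silyl ether is preferred to a benzyl ether (hydrogenolysis would attack the enal and the C2–O bond) and to an acetal (acid removal in the presence of the enal). The forward step must only avoid free phenoxide next to the enal.

**11 from 8 and 9 (C5–Cα of the side chain).** The three-carbon enal is cut from ring A at C5, giving aryl bromide 8 and acrolein diethyl acetal 9. A Heck coupling followed by acid hydrolysis of the alkenyl acetal 10 installs the chain with (E) geometry in one operation. Cutting the enal C=C bond instead would require a C5 aldehyde, which would compete as an electrophile in the key step. The bromide is inert there and, para to O1, it also weakens ring A as a donor, which the key step needs.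

**8 from 6 and 7 (C3–CH2OH and O1–C2, the key cut).** Removing the hydroxymethyl carbon as formaldehyde 7 and opening O1–C2 leaves the achiral (E)-2-hydroxystilbene 6. This takes away the ring and both stereocentres at once, and the forward reaction is redox-neutral and adds every atom of both partners. Neighbouring cuts (C2–C3, or C3–C3a by rearrangement) leave C3 at the wrong oxidation level or need a chiral precursor. The forward reaction must deliver four things:
- formaldehyde, not a proton, must be the electrophile;
- attack must occur through the alkene carbon next to ring A;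
- the phenol must trap the cation before a second formaldehyde does;
- a chiral acid must choose the face at C3, with C2 following as trans.

**6 from 5 and 3 (aryl–vinyl bond on ring A).** The stilbene is cut between ring A and the alkene, giving iodophenol 5 and styrene 3. A Heck coupling gives the (E)-alkene directly and tolerates the free phenol. The iodide reacts well before the bromide, so the C5 placeholder is carried through. The alternative cut through the C=C bond (carbonyl olefination) would meet a phenoxide-deactivated salicylaldehyde and uncertain geometry.

**3 from 2 from 1; 5 from 4.** Styrene 3 is the methylenation product of silyl-protected vanillin 2, made from vanillin 1. Iodophenol 5 comes from 4-bromo-2-methoxyphenol 4 by iodination at the only free position ortho to the hydroxyl. Both starting materials are cheap, and the two branches are two steps and one step long.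

## Roads not taken

**Alternative 1: three-component conjunctive coupling across C2 and C3.**
- Cut: C2–C1' (to ring B) and C3–C3a (to ring A); the heterocycle stays open.
- Forward key step: aryllithium A3 adds to the (E)-alkenyl pinacol boronate A2. With Pd(OAc)2 and a chiral MandyPhos ligand, the arylpalladium species from bromide A4 triggers a 1,2-metallate shift in the ate complex. The product is the anti 1,2-diaryl boronic ester A1.
- Merits: this is an established catalytic enantioselective reaction class, and here it is ahead of the chosen plan in precedent. It joins three simple pieces and places both benzylic carbons under catalyst control.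
- Weak points: no ring is formed. C–B oxidation, removal of two methoxymethyl groups, closure of O1–C2, acetal cleavage and a two-carbon homologation of the aldehyde must follow, roughly doubling the step count. Closure at a para-oxygenated benzylic carbinol goes through ionisation, so the configuration installed at the boron-bearing carbon is not carried through. A β-substituted alkenyl boronate, an ortho-substituted electrophile and a bromide (halide inhibition) are the demanding end of this coupling.
- Comparison: against the better precedent the chosen plan sets ring closure in the stereodefining step, full atom economy, a single protecting group and a known-chemistry fallback.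

**Alternative 2: formal [4+1] annulation of a nitrovinylphenol with a benzylic ylide.**
- Cut: C2–C3 and O1–C2.
- Forward key step: Cs2CO3 deprotonates a chiral benzylic sulfonium salt such as A7. The ylide adds to the nitroalkene carbon next to ring A of A6, and the ortho phenoxide displaces the sulfide at C2. The product is the trans nitromethyl dihydrobenzofuran A5.
- Merits: ring and both stereocentres form in one operation, the trans outcome is typical, and the C5 bromide is retained. Ylide annulations onto ortho-hydroxy nitrostyrenes are an established family, so this key step is arguably closer to known ground than step 5.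
- Weak points: the chiral sulfide is stoichiometric. The electron-rich benzylic sulfonium salt gives only a semi-stabilised ylide and can ionise before it adds. The enantiodetermining Michael addition sets C3 at a distance from the sulfur-borne chirality. C3 emerges as CH2NO2, so a Nef reaction and a reduction must follow, through an α-aryl β-aryloxy aldehyde prone to epimerisation and ring-opening β-elimination.
- Comparison: convergency is comparable. The chosen plan delivers CH2OH directly at the right oxidation level from a catalytic source of chirality and is about two steps shorter.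

**Alternative 3: oxidative ring contraction of a chiral flavanone.**
- Cut: C3–C3a, made by a 1,2-aryl shift; the five-membered ring derives from a six-membered one.
- Forward key step: flavanone A9 is treated with PhI(OAc)2 (a trivalent iodine reagent), H2SO4 and trimethyl orthoformate. The enol ether is iodinated at C3, the ring A carbon migrates from C4 to C3, and C4 leaves the ring as the methyl ester. The product is the trans ester A8.
- Merits: this ring contraction is the best precedented key step of the four on closely related flavanones. It is reliably trans and relays C2 to C3. In reliability it is better than the chosen plan.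
- Weak points: it needs an enantiopure flavanone (asymmetric oxa-Michael closure of a chalcone, or a resolution). Flavanones racemise by reversible opening to the chalcone, a real threat under the strongly acidic contraction. The ring B tosylate that tempers this must later be removed under nucleophilic or basic conditions that the enal and the C2 ether tolerate poorly. The oxidant is stoichiometric and the ester needs a separate reduction. The count is about nine to ten steps.
- Comparison: the chosen plan is shorter and sets the robust centre C3 directly instead of relying on the labile C2. It pays for this with an unproven key step.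

Key step: step 5

Assumption: the sense of induction of the confined acid on a 1,2-diarylethene is not established, so the route is written for whichever antipode delivers (3S). Paraformaldehyde is drawn as its monomer 7.

## Route

Step 1
Reactants: 1 vanillin (4-hydroxy-3-methoxybenzaldehyde)
Product: 2 3-methoxy-4-[(triisopropylsilyl)oxy]benzaldehyde
Conditions: TIPSCl, imidazole, DMF, rt
Reagents that add atoms: triisopropylsilyl chloride, CC(C)[Si](Cl)(C(C)C)C(C)C
Why: Imidazole-promoted silylation of a phenol is routine; the bulky triisopropylsilyl ether is chosen because it must later survive an ylide, a strong Brønsted acid and hot carbonate while leaving the para oxygen a good π-donor.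

Step 2
Reactants: 2 3-methoxy-4-[(triisopropylsilyl)oxy]benzaldehyde
Product: 3 (4-ethenyl-2-methoxyphenoxy)triisopropylsilane
Conditions: Ph3PCH3Br, KOtBu, THF, 0 °C to rt
Reagents that add atoms: methyltriphenylphosphonium bromide, C[P+](c1ccccc1)(c1ccccc1)c1ccccc1.[Br-]
Why: Wittig methylenation of an aryl aldehyde with the non-stabilised ylide; with the base kept just below one equivalent relative to the salt, no free alkoxide remains to attack the aryl silyl ether.

Step 3
Reactants: 4 4-bromo-2-methoxyphenol
Product: 5 4-bromo-2-iodo-6-methoxyphenol
Conditions: NIS, TsOH (cat.), MeCN, rt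
Reagents that add atoms: N-iodosuccinimide, O=C1CCC(=O)N1I
Why: Electrophilic aromatic iodination; the hydroxyl is the strongest director and its para position is blocked by bromine, so iodine should enter the one free ortho position.

Step 4
Reactants: 5 4-bromo-2-iodo-6-methoxyphenol; 3 (4-ethenyl-2-methoxyphenoxy)triisopropylsilane
Product: 6 4-bromo-2-methoxy-6-[(E)-2-{3-methoxy-4-[(triisopropylsilyl)oxy]phenyl}ethenyl]phenol
Conditions: Pd(OAc)2 (5 mol %), n-Bu4NCl, NaHCO3, DMF, 70 °C
Reagents that add atoms: none
Why: Mizoroki–Heck reaction under ligand-free Jeffery conditions; zerovalent palladium inserts into the C–I bond far faster than into the electron-rich C–Br bond at this temperature, the aryl group adds to the terminal alkene carbon and syn β-hydride elimination gives the (E)-stilbene, and free ortho-iodophenols are competent partners.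

Step 5
Reactants: 6 4-bromo-2-methoxy-6-[(E)-2-{3-methoxy-4-[(triisopropylsilyl)oxy]phenyl}ethenyl]phenol; 7 formaldehyde (charged as paraformaldehyde)
Product: 8 [(2R,3S)-5-bromo-7-methoxy-2-{3-methoxy-4-[(triisopropylsilyl)oxy]phenyl}-2,3-dihydro-1-benzofuran-3-yl]methanol (trans)
Conditions: (CH2O)n (1.5 equiv), the appropriate enantiomer of the iIDP Brønsted acid (N-triflyl imino-imidodiphosphate on two 3,3'-diaryl-BINOL units, 5 mol %), cyclohexane/CHCl3, −20 °C to rt; aq. NaHCO3 work-up
Reagents that add atoms: none
Why: Proposed new method: the confined acid protonates monomeric formaldehyde inside its chiral pocket, the stilbene carbon attached to ring A adds to it (new C3–CH2OH bond) so that positive charge develops on the carbon attached to ring B, where the para-silyloxy group holds it as a quinone-methide-like cation paired with the chiral anion, and the ring A hydroxyl then forms O1–C2; the closest known reaction type is the catalytic asymmetric intermolecular Prins reaction of aryl alkenes with paraformaldehyde under confined imino-imidodiphosphate acids (which ends in 1,3-dioxanes), together with electrophile-triggered cyclisations of 2-hydroxystilbenes to 2-aryl-2,3-dihydrobenzofurans. The five-membered ring closes by 5-exo-trig addition of the phenol oxygen to the exocyclic C2=C(ring B) bond of that cation, formally a 5-endo closure across the original alkene that only the stepwise cationic course makes possible. C3 is set in the C–C bond formation by the alkene face that the counter-anion leaves open (catalyst control); C2 is set relative to C3 by closure anti to the new CH2OH group, and since the C2–O1 bond of 8 is a para-silyloxybenzylic ether that can re-ionise under the acid, any cis isomer should drain to the more stable trans ring without touching C3. Four selectivities are needed: attack through the ring A terminus (ring B carries a para oxygen donor of roughly alkyl-ether strength, whereas the ring A hydroxyl is ortho, hydrogen-bonded to its methoxy neighbour and weakened by the para bromine, and only the desired cation has an intramolecular exit); formaldehyde and not a proton as electrophile (formaldehyde in excess buffers the acid, low temperature); phenol capture ahead of a second formaldehyde (unimolecular five-membered closure, formaldehyde kept near one equivalent); and no aromatic hydroxymethylation (ring A has no free ortho or para position and the silyl group shields ring B).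

Step 6
Reactants: 8 [(2R,3S)-5-bromo-7-methoxy-2-{3-methoxy-4-[(triisopropylsilyl)oxy]phenyl}-2,3-dihydro-1-benzofuran-3-yl]methanol; 9 acrolein diethyl acetal (3,3-diethoxyprop-1-ene)
Product: 11 (E)-3-[(2R,3S)-3-(hydroxymethyl)-7-methoxy-2-{3-methoxy-4-[(triisopropylsilyl)oxy]phenyl}-2,3-dihydro-1-benzofuran-5-yl]prop-2-enal, via alkenyl diethyl acetal 10 (not isolated)
Conditions: Pd(OAc)2 (3 mol %), n-Bu4NOAc, K2CO3, KCl, DMF, 90 °C; then 2 M HCl, rt
Reagents that add atoms: water, O
Why: Mizoroki–Heck coupling of an aryl bromide with acrolein diethyl acetal under acetate/carbonate/chloride conditions that steer β-hydride elimination to the conjugated (E)-alkenyl acetal and away from the ketene acetal, followed by acid hydrolysis in the same pot; the aldehyde is never exposed to the hot base and neither stereocentre is involved.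

Step 7
Reactants: 11 (E)-3-[(2R,3S)-3-(hydroxymethyl)-7-methoxy-2-{3-methoxy-4-[(triisopropylsilyl)oxy]phenyl}-2,3-dihydro-1-benzofuran-5-yl]prop-2-enal
Product: 12 balanophonin, (E)-3-[(2R,3S)-2-(4-hydroxy-3-methoxyphenyl)-3-(hydroxymethyl)-7-methoxy-2,3-dihydro-1-benzofuran-5-yl]prop-2-enal
Conditions: n-Bu4NF, AcOH, THF, 0 °C
Reagents that add atoms: none
Why: Fluoride cleavage of an aryl silyl ether; acetic acid buffering keeps the liberated phenol protonated, so that neither the enal nor the C2 benzylic ether meets a phenoxide.

## Compound list

1 | vanillin (4-hydroxy-3-methoxybenzaldehyde) | COc1cc(C=O)ccc1O | starting material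
2 | 3-methoxy-4-[(triisopropylsilyl)oxy]benzaldehyde | COc1cc(C=O)ccc1O[Si](C(C)C)(C(C)C)C(C)C | intermediate
3 | (4-ethenyl-2-methoxyphenoxy)triisopropylsilane | COc1cc(C=C)ccc1O[Si](C(C)C)(C(C)C)C(C)C | intermediate
4 | 4-bromo-2-methoxyphenol | COc1cc(Br)ccc1O | starting material
5 | 4-bromo-2-iodo-6-methoxyphenol | COc1cc(Br)cc(I)c1O | intermediate
6 | 4-bromo-2-methoxy-6-[(E)-2-{3-methoxy-4-[(triisopropylsilyl)oxy]phenyl}ethenyl]phenol | COc1cc(Br)cc(/C=C/c2ccc(O[Si](C(C)C)(C(C)C)C(C)C)c(OC)c2)c1O | intermediate
7 | formaldehyde (charged as paraformaldehyde) | C=O | starting material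
8 | [(2R,3S)-5-bromo-7-methoxy-2-{3-methoxy-4-[(triisopropylsilyl)oxy]phenyl}-2,3-dihydro-1-benzofuran-3-yl]methanol (trans) | COc1cc([C@@H]2Oc3c(OC)cc(Br)cc3[C@H]2CO)ccc1O[Si](C(C)C)(C(C)C)C(C)C | intermediate
9 | acrolein diethyl acetal (3,3-diethoxyprop-1-ene) | C=CC(OCC)OCC | starting material
10 | [(2R,3S)-5-[(E)-3,3-diethoxyprop-1-en-1-yl]-7-methoxy-2-{3-methoxy-4-[(triisopropylsilyl)oxy]phenyl}-2,3-dihydro-1-benzofuran-3-yl]methanol | COc1cc([C@@H]2Oc3c(OC)cc(/C=C/C(OCC)OCC)cc3[C@H]2CO)ccc1O[Si](C(C)C)(C(C)C)C(C)C | intermediate
11 | (E)-3-[(2R,3S)-3-(hydroxymethyl)-7-methoxy-2-{3-methoxy-4-[(triisopropylsilyl)oxy]phenyl}-2,3-dihydro-1-benzofuran-5-yl]prop-2-enal | COc1cc([C@@H]2Oc3c(OC)cc(/C=C/C=O)cc3[C@H]2CO)ccc1O[Si](C(C)C)(C(C)C)C(C)C | intermediate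
12 | balanophonin, (E)-3-[(2R,3S)-2-(4-hydroxy-3-methoxyphenyl)-3-(hydroxymethyl)-7-methoxy-2,3-dihydro-1-benzofuran-5-yl]prop-2-enal | COc1cc([C@@H]2Oc3c(OC)cc(/C=C/C=O)cc3[C@H]2CO)ccc1O | target

## Step count and least certain steps

Total step count: 7. Longest linear sequence: 6 (steps 1, 2, 4, 5, 6, 7 from vanillin).

**Step 5 (key step, proposed new method).** Several processes can divert it:
- Protonation of the electron-rich stilbene followed by phenol capture (plain hydroalkoxylation) would give the ring without the hydroxymethyl group.
- A second formaldehyde could win the cation. The parent reaction is thought to run through an activated formaldehyde oligomer that closes a 1,3-dioxane almost in concert.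
- Attack through the ring B terminus (the ortho-quinone-methide manifold of ring A) would lead to open-chain or dioxane products.
- A hemiformal of the ring A phenol could engage the alkene intramolecularly.
- An internal 1,2-diarylethene may fit the confined pocket poorly, giving low facial selectivity.

A dioxane or formal by-product still carries a para-silyloxybenzylic C–O bond. Mild acid methanolysis of the crude mixture may therefore funnel such material to 8 through the same cation.

The fallback uses known chemistry, sets out from aldehyde 2 and iodophenol 5, and rejoins the route at 8: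
- NaBH4 reduction of 2 gives [3-methoxy-4-(triisopropylsilyloxy)phenyl]methanol F1.
- Mitsunobu etherification of F1 with 5 (PPh3, diisopropyl azodicarboxylate) gives {4-[(4-bromo-2-iodo-6-methoxyphenoxy)methyl]-2-methoxyphenoxy}triisopropylsilane F2.
- Coupling of the aryl iodide with ethyl diazoacetate (Pd(PPh3)4, Ag2CO3, Et3N) gives ethyl 2-(5-bromo-3-methoxy-2-{[3-methoxy-4-(triisopropylsilyloxy)benzyl]oxy}phenyl)-2-diazoacetate F3.
- Rh2(S-PTTL)4 (dirhodium tetrakis[N-phthaloyl-(S)-tert-leucinate], or its antipode as needed for 2R) effects enantioselective intramolecular carbene insertion into the benzylic C–H bond. This gives the cis ester ethyl (2R,3S)-5-bromo-7-methoxy-2-[3-methoxy-4-(triisopropylsilyloxy)phenyl]-2,3-dihydro-1-benzofuran-3-carboxylate F4.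
- NaOEt in EtOH epimerises C3 to the trans ester ethyl (2R,3R)-5-bromo-7-methoxy-2-[3-methoxy-4-(triisopropylsilyloxy)phenyl]-2,3-dihydro-1-benzofuran-3-carboxylate F5.
- i-Bu2AlH reduction of F5 gives 8.

**Step 4.** Once the iodide is consumed, oxidative addition at the C–Br bond of product or starting material could begin and lead to oligomers. The electron-rich styrene may also polymerise or insert with the wrong regiochemistry (1,1-diarylethene formation), and the phenoxide may slow the catalyst. The fallback changes the bond-forming event to a cross-coupling, sets out from 2 and 5, and returns at 6. A boron-Wittig reaction of 2 with bis(pinacolato)borylmethane and lithium 2,2,6,6-tetramethylpiperidide gives (E)-2-{2-[3-methoxy-4-(triisopropylsilyloxy)phenyl]ethenyl}-4,4,5,5-tetramethyl-1,3,2-dioxaborolane F6. Suzuki–Miyaura coupling of F6 with 5 at the iodide (Pd(dppf)Cl2, aqueous K3PO4, THF, 40 °C) gives 6.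

**Step 6.** β-Hydride elimination toward the acetal carbon would lead to the saturated ester after hydrolysis. Hot carbonate could also remove the silyl group early, and the resulting phenoxide could open the ring at C2. Slow oxidative addition at the electron-rich bromide would let the ligand-free catalyst aggregate. The fallback sets out from 8 and returns at 10 and then 11. A Suzuki–Miyaura coupling with the commercial reagent (E)-2-(3,3-diethoxyprop-1-enyl)-4,4,5,5-tetramethyl-1,3,2-dioxaborolane (Pd(dppf)Cl2, aqueous K3PO4, dioxane, 70 °C) forms the same alkenyl acetal 10 with its geometry preset. The same dilute-acid hydrolysis then gives 11. No new compound is made.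

**Step 7.** Even buffered fluoride may generate enough phenoxide for conjugate addition to the enal, or for opening at C2 through the para-quinone methide with loss of the trans relationship. The fallback reorders the end game so that fluoride never meets the enal; it sets out from 8 and returns at 12. Desilylation of 8 with n-Bu4NF gives 4-[(2R,3S)-5-bromo-3-(hydroxymethyl)-7-methoxy-2,3-dihydro-1-benzofuran-2-yl]-2-methoxyphenol F7. Suzuki–Miyaura coupling of F7 with the same alkenylboronate gives 4-[(2R,3S)-5-[(E)-3,3-diethoxyprop-1-enyl]-3-(hydroxymethyl)-7-methoxy-2,3-dihydro-1-benzofuran-2-yl]-2-methoxyphenol F8, which is not isolated. Dilute acid at room temperature then releases 12.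

## Further compounds

F1 | step 5 | [3-methoxy-4-(triisopropylsilyloxy)phenyl]methanol | COc1cc(CO)ccc1O[Si](C(C)C)(C(C)C)C(C)C
F2 | step 5 | {4-[(4-bromo-2-iodo-6-methoxyphenoxy)methyl]-2-methoxyphenoxy}triisopropylsilane | COc1cc(COc2c(I)cc(Br)cc2OC)ccc1O[Si](C(C)C)(C(C)C)C(C)C
F3 | step 5 | ethyl 2-(5-bromo-3-methoxy-2-{[3-methoxy-4-(triisopropylsilyloxy)benzyl]oxy}phenyl)-2-diazoacetate | CCOC(=O)C(=[N+]=[N-])c1cc(Br)cc(OC)c1OCc1ccc(O[Si](C(C)C)(C(C)C)C(C)C)c(OC)c1
F4 | step 5 | ethyl (2R,3S)-5-bromo-7-methoxy-2-[3-methoxy-4-(triisopropylsilyloxy)phenyl]-2,3-dihydro-1-benzofuran-3-carboxylate (cis) | COc1cc([C@@H]2Oc3c(OC)cc(Br)cc3[C@@H]2C(=O)OCC)ccc1O[Si](C(C)C)(C(C)C)C(C)C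
F5 | step 5 | ethyl (2R,3R)-5-bromo-7-methoxy-2-[3-methoxy-4-(triisopropylsilyloxy)phenyl]-2,3-dihydro-1-benzofuran-3-carboxylate (trans) | COc1cc([C@@H]2Oc3c(OC)cc(Br)cc3[C@H]2C(=O)OCC)ccc1O[Si](C(C)C)(C(C)C)C(C)C
F6 | step 4 | (E)-2-{2-[3-methoxy-4-(triisopropylsilyloxy)phenyl]ethenyl}-4,4,5,5-tetramethyl-1,3,2-dioxaborolane | COc1cc(/C=C/B2OC(C)(C)C(C)(C)O2)ccc1O[Si](C(C)C)(C(C)C)C(C)C
F0 | step 6 | none | none
F7 | step 7 | 4-[(2R,3S)-5-bromo-3-(hydroxymethyl)-7-methoxy-2,3-dihydro-1-benzofuran-2-yl]-2-methoxyphenol | COc1cc([C@@H]2Oc3c(OC)cc(Br)cc3[C@H]2CO)ccc1O
F8 | step 7 | 4-[(2R,3S)-5-[(E)-3,3-diethoxyprop-1-enyl]-3-(hydroxymethyl)-7-methoxy-2,3-dihydro-1-benzofuran-2-yl]-2-methoxyphenol | COc1cc([C@@H]2Oc3c(OC)cc(/C=C/C(OCC)OCC)cc3[C@H]2CO)ccc1O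
A1 | alternative 1 | 2-[(1R,2S)-3-[(tert-butyldimethylsilyl)oxy]-2-[5-(1,3-dioxolan-2-yl)-3-methoxy-2-(methoxymethoxy)phenyl]-1-[3-methoxy-4-(methoxymethoxy)phenyl]propyl]-4,4,5,5-tetramethyl-1,3,2-dioxaborolane (anti) | COCOc1ccc(cc1OC)[C@H](B2OC(C)(C)C(C)(C)O2)[C@H](CO[Si](C)(C)C(C)(C)C)c1cc(C2OCCO2)cc(OC)c1OCOC
A2 | alternative 1 | (E)-tert-butyldimethyl{[3-(4,4,5,5-tetramethyl-1,3,2-dioxaborolan-2-yl)prop-2-en-1-yl]oxy}silane | CC(C)(C)[Si](C)(C)OC/C=C/B1OC(C)(C)C(C)(C)O1
A3 | alternative 1 | [3-methoxy-4-(methoxymethoxy)phenyl]lithium | [Li]c1ccc(OCOC)c(OC)c1
A4 | alternative 1 | 2-[3-bromo-5-methoxy-4-(methoxymethoxy)phenyl]-1,3-dioxolane | COCOc1c(Br)cc(C2OCCO2)cc1OC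
A5 | alternative 2 | (2R,3S)-5-bromo-7-methoxy-2-[3-methoxy-4-(methoxymethoxy)phenyl]-3-(nitromethyl)-2,3-dihydro-1-benzofuran (trans) | COc1cc([C@@H]2Oc3c(OC)cc(Br)cc3[C@H]2C[N+](=O)[O-])ccc1OCOC
A6 | alternative 2 | 4-bromo-2-methoxy-6-[(E)-2-nitroethenyl]phenol | COc1cc(Br)cc(/C=C/[N+](=O)[O-])c1O
A7 | alternative 2 | (2R,5R)-1-[3-methoxy-4-(methoxymethoxy)benzyl]-2,5-dimethylthiolan-1-ium trifluoromethanesulfonate | C[C@@H]1CC[C@@H](C)[S+]1Cc1ccc(OCOC)c(OC)c1.[O-]S(=O)(=O)C(F)(F)F
A8 | alternative 3 | methyl (2R,3R)-5-bromo-7-methoxy-2-{3-methoxy-4-[(4-methylbenzenesulfonyl)oxy]phenyl}-2,3-dihydro-1-benzofuran-3-carboxylate (trans) | COc1cc([C@@H]2Oc3c(OC)cc(Br)cc3[C@H]2C(=O)OC)ccc1OS(=O)(=O)c1ccc(C)cc1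
A9 | alternative 3 | (2R)-6-bromo-8-methoxy-2-{3-methoxy-4-[(4-methylbenzenesulfonyl)oxy]phenyl}-2,3-dihydro-4H-chromen-4-one | COc1cc([C@@H]2Oc3c(OC)cc(Br)cc3C(=O)C2)ccc1OS(=O)(=O)c1ccc(C)cc1
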